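(The runs are calculated for an exercise, and the scatter is random.)

**Setting.** Temperature was the setting the earlier runs never moved, so I bracketed epsilon, the flask at the 80 °C of the north run, and left the hotter and cooler flasks to a guess.

| flask | starting material | partner | temperature | remark | time |
|---|---|---|---|---|---|
| north | 0.050 M | 0.13 M | 80 °C | run made earlier |  |
| epsilon | 0.10 M | 0.130 M | 80 °C |  | 20 min |
| zeta | 0.10 M | 0.130 M | 60 °C |  | 20 min |
| theta | 0.10 M | 0.130 M | 100 °C |  | 20 min |
| delta | 0.10 M | 0.130 M |  | at 100 °C until 4.0 min, from then on at 60 °C | 20 min |

north run (percent of the starting material charged)

| time / s | target / % | homo product / % | side product / % |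
|---|---|---|---|
| 10.0 | 0 | 1 | 2 |
| 30.0 | 4 | 0 | 4 |
| 60.0 | 6 | 0 | 14 |
| 80.0 | 8 | 2 | 18 |
| 120 | 14 | 3 | 28 |

(each reading ± 1.5 percentage points)

- percentages count the starting material that a species holds: one homo product counts as two
- a reading or a percentage of target counts all its forms, free or not
- the earlier runs do not show what temperature does; that part of a forecast is a guess

- which flask leads in share of target in all that became target or homo product or side product ("all alike" within 1.5 percentage points) (epsilon / zeta / theta / delta / all alike)
- share of target in all that became target or homo product or side product, epsilon
- share of target in all that became target or homo product or side product, zeta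
- share of target in all that became target or homo product or side product, theta
- share of target in all that became target or homo product or side product, delta

**The balance.** In epsilon the limiting reagent is starting material, 0.10 M against 0.130 M of partner. I assumed that it ends as target, homo product or side product. Let S be the target share among these, h the homo share, and r the ratio of target to side product, so that S is (one minus h) times r/(r plus one). I also assumed that target takes partner and side product does not, so r = g c, where c is the partner level. Here g is the selectivity factor, target per side product per unit of partner concentration. The last north reading gives g = 3.85 L mol⁻¹.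

**Upper bound.** With h zero and c at its charge, S is 33.3%.

**Lower bound.** I held c for the whole run at the charge less one partner per target at the upper bound, which is 0.0967 M. The north run reads h as 6.67%. Supposing homo product second order, I scaled h with the charge of starting material to 13.3%. That gives S = 23.5%.

**The result.** The forecast put epsilon at 29%, inside my bracket, with zeta 33%, theta 25% and delta 26%, saying “Temperature is a guess”. The flasks gave 24.7% for epsilon, above my lower bound and below my upper one , with 30.6% for zeta, 19.5% for theta and 19.5% for delta, so zeta led.

    starting material → intermediate (k = 0.00310 s⁻¹, Ea = 91.0 kJ mol⁻¹)
    partner + target ⇌ idle adduct, settled at all times (K = 110 L mol⁻¹, ΔH = −20.0 kJ mol⁻¹)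
    2 intermediate → homo product (k = 0.00280 L mol⁻¹ s⁻¹, Ea = 55.0 kJ mol⁻¹)
    partner + intermediate → target (k = 0.00370 L mol⁻¹ s⁻¹, Ea = 81.0 kJ mol⁻¹)
    intermediate → side product (k = 6.70 × 10⁻⁴ s⁻¹, Ea = 104 kJ mol⁻¹)
    (constants at 60 °C)

**Hot flask.** Theta's target and side product over its charged partner give g = 1.94 L mol⁻¹, less than the north reading. On the difference in share between theta and zeta, the largest single effect is what temperature does to the path from intermediate to side product: without it, theta minus zeta goes from −11 percentage points to 38 points. For a neighbour of theta, charged with 0.033 M of partner, theta's g gives r = 0.0640 and, with h left out, S = 6.01%. The computed flask gives 5.77%.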